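## Retrosynthetic overview
- The C11–OH/Δ6 unit comes from a singlet-oxygen ene transposition of a 7(11)-en-8-one. The ester comes from the 3β,4α-diol and (R)-2-methylbutanoic acid.
- The 3β,4α-diol comes from the 4α-hydroxy-3-ketone, which comes from α-face ketohydroxylation of eudesma-3,7(11)-dien-8-one.
- The key disconnection is C5–C10. It is a catalytic, enantioselective, proton-initiated transannular cyclisation of achiral germacrone: H+ adds at C1, the eudesm-4-yl cation forms, and H-3 is lost. This copies the germacrane → eudesmane step in the laboratory.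
- Ring order: the ten-membered ring (nature's farnesyl 1,10-closure) is bought with germacrone. The single C5–C10 bond then creates rings A and B at the same time, and no further ring is formed.

Assumption: germacrone (bulk isolate of zdravetz oil) and (R)-2-methylbutanoic acid are bought; the catalyst antipode that leads to the (5R,10R) series cannot be predicted, and one screening experiment fixes it.

Eudesmane numbering is used throughout. The 10-CH3 is β and axial, and H-5 is α.

## Route

Step 1
Reactants: 1 germacrone
Product: 3 (5R,10R)-eudesma-3,7(11)-dien-8-one, via eudesm-4-yl cation 2 (not isolated)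
Conditions: imidodiphosphorimidate Brønsted acid {[3,3'-Ar2-1,1'-binaphthyl-2,2'-diolate]P(=NSO2CF3)}2NH, Ar = 3,5-(CF3)2C6H3 (5 mol %, as the single enantiomer that gives (5R,10R)-3), dry CHCl3, −20 °C
Reagents that add atoms: none
Why: Proposed new method: germacrone is achiral only because its two planar-chiral crossed conformers interconvert fast relative to a slow catalytic reaction, its E,E-1(10),4-diene is pre-folded so that Markovnikov protonation at C1 is concerted with C10–C5 bonding through a chair–chair array (hence the trans-decalin with 5α-H anti to 10β-CH3), and a confined chiral acid that accepts only one conformer should make this a dynamic kinetic asymmetric transannular cation–olefin cyclisation that fixes C5 and C10 in one event, after which the counter-anion removes the axial H-3α of 2 to give the Δ3 alkene, which lacks transannular assistance and is not re-protonated at this temperature; the closest known reaction types are the racemic sulfonic-acid cyclisation of germacrone to selinadienones and the imidodiphosphorimidate-catalysed asymmetric proton-initiated polyene cyclisations and hydrofunctionalisations of unactivated alkenes.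

Step 2
Reactants: 3 (5R,10R)-eudesma-3,7(11)-dien-8-one
Product: 4 (4S,5R,10R)-4-hydroxyeudesm-7(11)-ene-3,8-dione
Conditions: RuCl3 (1 mol %), KHSO5 (as 2KHSO5·KHSO4·K2SO4), NaHCO3, EtOAc/MeCN/H2O, rt, minutes
Reagents that add atoms: potassium peroxymonosulfate KHSO5, [K+].[O-]S(=O)(=O)OO (terminal source of both new oxygen atoms, relayed by RuO4)
Why: RuO4-catalysed ketohydroxylation: RuO4 made in situ adds suprafacially ([3+2]) to the electron-rich trisubstituted Δ3 alkene, much faster than to the tetrasubstituted carbonyl-deactivated C7=C11 alkene, and from the α face because the axial 10β-methyl screens the β face, so C4 gets 4α-OH/4β-CH3 while the secondary C3–O terminus is oxidised on to the ketone in the same cycle.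

Step 3
Reactants: 4 (4S,5R,10R)-4-hydroxyeudesm-7(11)-ene-3,8-dione
Product: 5 (3S,4S,5R,10R)-3,4-dihydroxyeudesm-7(11)-en-8-one
Conditions: NaBH4, CH2Cl2/MeOH 1:1, −78 °C; aq NH4Cl
Reagents that add atoms: none
Why: Chemoselective borohydride 1,2-reduction: at −78 °C the inductively activated saturated α-hydroxy ketone reacts far faster than the hindered conjugated C8 enone, and hydride enters axially from the α face (the β face is closed by the axial 4β- and 10β-methyl groups), which gives the equatorial 3β-alcohol trans to the 4α-OH.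

Step 4
Reactants: 5 (3S,4S,5R,10R)-3,4-dihydroxyeudesm-7(11)-en-8-one; 6 (R)-2-methylbutanoic acid
Product: 7 (3S,4S,5R,10R)-4-hydroxy-8-oxoeudesm-7(11)-en-3-yl (2R)-2-methylbutanoate
Conditions: 6 (1.3 equiv), N,N'-dicyclohexylcarbodiimide, 4-(dimethylamino)pyridine (10 mol %), CH2Cl2, 0 °C to rt
Reagents that add atoms: 6 (R)-2-methylbutanoic acid, CC[C@@H](C)C(=O)O
Why: Steglich esterification: only the secondary equatorial 3β-OH is acylated (the tertiary 4α-OH is inert), the stereocentre of the acid is kept at low temperature with catalytic base, and any core of the wrong enantiomeric series becomes a diastereomer that is removed by chromatography or crystallisation.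

Step 5
Reactants: 7 (3S,4S,5R,10R)-4-hydroxy-8-oxoeudesm-7(11)-en-3-yl (2R)-2-methylbutanoate
Product: 9 (3S,4S,5R,10R)-4,11-dihydroxy-8-oxoeudesm-6-en-3-yl (2R)-2-methylbutanoate, via 11-hydroperoxide 8 (not isolated)
Conditions: O2, 5,10,15,20-tetraphenylporphyrin (1 mol %), white LED, CH2Cl2, 0 °C; then PPh3, 0 °C to rt
Reagents that add atoms: dioxygen, O=O
Why: Schenck ene reaction followed by phosphine reduction: singlet oxygen reacts with s-cis-locked α-alkylidene ketones (pulegone type) with geminal selectivity, so it abstracts the axial H-6β of the CH2 geminal to the carbonyl and binds at C11, which moves the alkene to C6=C7 and, after O–O reduction of 8 by PPh3, leaves the tertiary C11 alcohol without touching any stereocentre.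

## Compound list
1 | germacrone, (E,E)-germacra-1(10),4,7(11)-trien-8-one (achiral) | C/C1=C\CC(=C(C)C)C(=O)C/C(C)=C/CC1 | starting material
2 | 8-oxoeudesm-7(11)-en-4-yl cation (trans-decalin, 5α-H, 10β-CH3, tertiary cation at C4) | C[C+]1CCC[C@]2(C)CC(=O)C(=C(C)C)C[C@@H]12 | intermediate
3 | (5R,10R)-eudesma-3,7(11)-dien-8-one (5α-H, 10β-CH3) | CC1=CCC[C@]2(C)CC(=O)C(=C(C)C)C[C@@H]12 | intermediate
4 | (4S,5R,10R)-4-hydroxyeudesm-7(11)-ene-3,8-dione (4α-OH, 4β-CH3) | O=C1CC[C@]2(C)CC(=O)C(=C(C)C)C[C@H]2[C@]1(C)O | intermediate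
5 | (3S,4S,5R,10R)-3,4-dihydroxyeudesm-7(11)-en-8-one (3β-OH, 4α-OH, both equatorial) | O[C@H]1CC[C@]2(C)CC(=O)C(=C(C)C)C[C@H]2[C@]1(C)O | intermediate
6 | (R)-2-methylbutanoic acid | CC[C@@H](C)C(=O)O | starting material
7 | (3S,4S,5R,10R)-4-hydroxy-8-oxoeudesm-7(11)-en-3-yl (2R)-2-methylbutanoate | CC[C@@H](C)C(=O)O[C@H]1CC[C@]2(C)CC(=O)C(=C(C)C)C[C@H]2[C@]1(C)O | intermediate
8 | (3S,4S,5R,10R)-11-hydroperoxy-4-hydroxy-8-oxoeudesm-6-en-3-yl (2R)-2-methylbutanoate | CC[C@@H](C)C(=O)O[C@H]1CC[C@]2(C)CC(=O)C(C(C)(C)OO)=C[C@H]2[C@]1(C)O | intermediate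
9 | (3S,4S,5R,10R)-4,11-dihydroxy-8-oxoeudesm-6-en-3-yl (2R)-2-methylbutanoate (CNP0201989.1) | CC[C@@H](C)C(=O)O[C@H]1CC[C@]2(C)CC(=O)C(C(C)(C)O)=C[C@H]2[C@]1(C)O | target

## Count and risks
Total step count: 5. Longest linear sequence: 5 steps (1 → 9). Compound 6 is bought and enters in step 4.

**Step 1** is the most likely to fail.
- The level and sense of induction are unknown.
- The ketone may buffer the acid.
- Proton loss may give Δ3, Δ4(15) and Δ4 isomers together.

The fallback sets out from 1 and comes back at 3. It relays chirality through an epoxide instead of a chiral proton.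
- Shi epoxidation uses 1,2:4,5-di-O-isopropylidene-β-D-erythro-2,3-hexodiulo-2,6-pyranose, KHSO5 and K2CO3 in MeCN/dimethoxymethane/water at 0 °C.
- It is expected to attack the Δ1(10) alkene preferentially and gives (1R,10R)-1,10-epoxygermacra-4,7(11)-dien-8-one F1. The minor 4,5-epoxide is removed by chromatography.
- Catalytic p-toluenesulfonic acid in CH2Cl2 starts the epoxide-initiated transannular cyclisation. C5 opens C10 anti and stereospecifically, so the epoxide configuration is passed to C5 and C10. The product is 1β-hydroxyeudesma-3,7(11)-dien-8-one F2.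
- 1,1'-Thiocarbonyldiimidazole converts it into O-(8-oxoeudesma-3,7(11)-dien-1β-yl) imidazole-1-carbothioate F3.
- Barton–McCombie deoxygenation (Bu3SnH, 2,2'-azobis(2-methylpropionitrile), toluene, 80 °C) gives 3.

**Step 2** may suffer C3–C4 cleavage, or competing attack at C7=C11.

The fallback sets out from 3 and comes back at 4. It separates the two oxidation events.
- Upjohn dihydroxylation (OsO4 cat., N-methylmorpholine N-oxide, acetone/water) from the α face gives (3R,4S,5R,10R)-3,4-dihydroxyeudesm-7(11)-en-8-one F4, the 3α,4α-cis-diol.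
- Its only secondary alcohol is then oxidised under Parikh–Doering conditions (SO3·pyridine, DMSO, Et3N) to 4.

**Step 5** may be slow because the alkene is electron-poor. Hydrogen abstraction from a C11 methyl may also compete and give the 7-hydroperoxy-11(12)-ene.

The fallback sets out from 7 and comes back at 9. It replaces the ene reaction by epoxidation, reduction and dehydrogenation.
- Dimethyldioxirane in acetone gives the 7α,11-epoxide of 7, (3S,4S,5R,10R)-7α,11-epoxy-4-hydroxy-8-oxoeudesman-3-yl (2R)-2-methylbutanoate F5. Either epoxide epimer serves.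
- SmI2 in THF/MeOH at −78 °C cleaves the Cα–O bond to give the β-hydroxy ketone (3S,4S,5R,10R)-4,11-dihydroxy-8-oxo-7αH-eudesman-3-yl (2R)-2-methylbutanoate F6.
- 2-Iodoxybenzoic acid in DMSO at 70 °C dehydrogenates it. Because C10 is quaternary, only the Δ6 enone can form, and this is 9.

## Further compounds
F1 | step 1 | (1R,10R)-1,10-epoxygermacra-4,7(11)-dien-8-one | C/C1=C\CC(=C(C)C)C(=O)C[C@@]2(C)O[C@@H]2CC1
F2 | step 1 | (1R,5S,10R)-1-hydroxyeudesma-3,7(11)-dien-8-one (1β-OH) | CC1=CC[C@@H](O)[C@]2(C)CC(=O)C(=C(C)C)C[C@@H]12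
F3 | step 1 | O-(8-oxoeudesma-3,7(11)-dien-1β-yl) imidazole-1-carbothioate | CC1=CC[C@@H](OC(=S)n3ccnc3)[C@]2(C)CC(=O)C(=C(C)C)C[C@@H]12
F4 | step 2 | (3R,4S,5R,10R)-3,4-dihydroxyeudesm-7(11)-en-8-one (3α,4α-diol) | O[C@@H]1CC[C@]2(C)CC(=O)C(=C(C)C)C[C@H]2[C@]1(C)O
F5 | step 5 | (3S,4S,5R,10R)-7α,11-epoxy-4-hydroxy-8-oxoeudesman-3-yl (2R)-2-methylbutanoate | CC[C@@H](C)C(=O)O[C@H]1CC[C@]2(C)CC(=O)[C@]3(OC3(C)C)C[C@H]2[C@]1(C)O
F6 | step 5 | (3S,4S,5R,10R)-4,11-dihydroxy-8-oxo-7αH-eudesman-3-yl (2R)-2-methylbutanoate | CC[C@@H](C)C(=O)O[C@H]1CC[C@]2(C)CC(=O)[C@@H](C(C)(C)O)C[C@H]2[C@]1(C)O
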